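## Retrosynthetic overview

1. Target ⇐ its C2 phenyl sulfone ⇐ radical (3+3) annulation: ring A is opened at C3–C4 and C1–C10 to a monocyclic ring B 1,4-diene (isopropenyl on C5, exocyclic methylene at C10) plus 2,3-bis(phenylsulfonyl)propene as the C1–C3 unit.
2. Enabling feature: in ring A, C4 (gem-dimethyl) and C10 (angular methyl) are both quaternary, both carry a methyl group and are 1,3-related through C5. Each is therefore the tertiary radical formed when H• adds to a =CH2 group, and a three-carbon 1,3-bis-acceptor can be stitched between them.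
3. Ring B (C5, C6, C9 stereocentres, C7=C8) ⇐ enantioselective Diels–Alder reaction of a (R)-linalool-derived 1-silyloxy diene (C6–C9, C11–C17) with penta-3,4-dien-2-one (C4, C5, C10, C18, C20); the acetyl group is then methylenated to the isopropenyl group.
4. The C6 butanoate is set by Mitsunobu inversion on the monocycle; C13 comes unchanged from (R)-linalool.
5. Ring order: ring B first (Diels–Alder), ring A second (annulation).

Key step: step 9

Remarks on the chemistry:
- Labdane numbering (C1–C20) is used for all ring compounds; α/β refer to the usual drawing of the target (C20 methyl β).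
- For the oxazaborolidinium catalyst of step 5, the enantiomer that furnishes the (5S,6R,9S) adduct is the one used.
- (R)-(−)-Linalool, (±)-pent-4-yn-2-ol and 2,3-bis(phenylsulfonyl)prop-1-ene are taken as purchased.

## Route

Step 1
Reactants: 1 (R)-(−)-linalool
Product: 2 (2E,6R)-6-hydroxy-2,6-dimethylocta-2,7-dienal
Conditions: SeO2 (1.1 equiv), 1,4-dioxane, 80 °C
Reagents that add atoms: selenium dioxide, O=[Se]=O
Why: Riley allylic oxidation (ene reaction then [2,3]-sigmatropic shift) of the electron-rich trisubstituted alkene takes place at the (E)-methyl group and should give the (E)-enal while the vinyl carbinol and its stereocentre are untouched.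

Step 2
Reactants: 2 (2E,6R)-6-hydroxy-2,6-dimethylocta-2,7-dienal
Product: 4 (7R)-7-hydroxy-3,7-dimethylnona-2,8-dienal (2E/2Z mixture), via methyl dienyl ether 3 (not isolated)
Conditions: Ph3P(CH2OMe)Cl, KHMDS, THF, −78 → 0 °C; then 5% aq. oxalic acid, THF, rt
Reagents that add atoms: (methoxymethyl)triphenylphosphonium chloride, COC[P+](c1ccccc1)(c1ccccc1)c1ccccc1.[Cl-]; water, O
Why: Wittig methoxymethylenation followed by mild acid hydrolysis of the dienyl ether is a one-carbon homologation that should give the conjugated 3-methyl-2-enal, whose 2E/2Z ratio is irrelevant because this double bond becomes the central single bond of the diene; no stereocentre is formed.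

Step 3
Reactants: 4 (7R)-7-hydroxy-3,7-dimethylnona-2,8-dienal
Product: 5 (1E,3E,7R)-1,7-bis[(tert-butyldimethylsilyl)oxy]-3,7-dimethylnona-1,3,8-triene
Conditions: TBSOTf (2.5 equiv), Et3N, CH2Cl2, −78 → 0 °C
Reagents that add atoms: tert-butyldimethylsilyl trifluoromethanesulfonate, CC(C)(C)[Si](C)(C)OS(=O)(=O)C(F)(F)F
Why: Soft enolisation (O-silylation, then γ-deprotonation at the CH2 group towards the more substituted conjugated diene) should give the (1E,3E)-1-silyloxy diene from the s-trans enal and silylates the tertiary alcohol in the same flask, any minor diene isomers being unreactive in step 5.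

Step 4
Reactants: 6 (±)-pent-4-yn-2-ol
Product: 8 penta-3,4-dien-2-one, via pent-4-yn-2-one 7 (not isolated)
Conditions: Dess–Martin periodinane, CH2Cl2, 0 °C; then Et3N (5 mol%), 0 °C; used as a CH2Cl2 solution
Reagents that add atoms: none
Why: Dess–Martin oxidation gives the β,γ-alkynyl ketone, which should undergo base-catalysed propargyl–allenyl isomerisation to the conjugated allenyl ketone; no stereocentre is involved.

Step 5
Reactants: 5 (1E,3E,7R)-1,7-bis[(tert-butyldimethylsilyl)oxy]-3,7-dimethylnona-1,3,8-triene; 8 penta-3,4-dien-2-one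
Product: 9 1-[(1S,2R,5S)-2-[(tert-butyldimethylsilyl)oxy]-5-[(3R)-3-[(tert-butyldimethylsilyl)oxy]-3-methylpent-4-en-1-yl]-4-methyl-6-methylidenecyclohex-3-en-1-yl]ethan-1-one (C5 acetyl, C6 OTBS and C9 side chain all cis, β)
Conditions: 3,3-diphenyl-1-(2-methylphenyl)hexahydropyrrolo[1,2-c][1,3,2]oxazaborole·HNTf2 (20 mol%, enantiomer as required for 9), CH2Cl2, −78 → −40 °C; Et3N quench
Reagents that add atoms: none
Why: Lewis acid-catalysed Diels–Alder reaction at the conjugated C=C of the allenyl ketone, in which the silyloxy terminus C6 bonds to the acyl-bearing carbon C5 and the nucleophilic terminus C9 to the central allene carbon C10, the endo acetyl group and the (1E,3E)-diene geometry place the C5, C6 and C9 substituents mutually cis, and the cationic oxazaborolidine shields one face of the bound dienophile to fix the absolute configuration.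

Step 6
Reactants: 9 the all-cis Diels–Alder adduct (methyl ketone)
Product: 10 tert-butyl{[(1R,4S,6S)-4-[(3R)-3-[(tert-butyldimethylsilyl)oxy]-3-methylpent-4-en-1-yl]-3-methyl-5-methylidene-6-(prop-1-en-2-yl)cyclohex-2-en-1-yl]oxy}dimethylsilane
Conditions: Cp2TiMe2 (2.5 equiv), toluene, 65 °C, dark
Reagents that add atoms: dimethyltitanocene (Cp2TiMe2), C[Ti](C)(C1C=CC=C1)C1C=CC=C1
Why: Petasis methylenation through Cp2Ti=CH2 is non-basic, so the β-silyloxy ketone with its doubly activated C5–H should be converted into the isopropenyl group without β-elimination, epimerisation at C5 or migration of the exocyclic alkene.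

Step 7
Reactants: 10 the bis-silyl ether 1,4-diene
Product: 11 (1R,4S,6S)-4-[(3R)-3-hydroxy-3-methylpent-4-en-1-yl]-3-methyl-5-methylidene-6-(prop-1-en-2-yl)cyclohex-2-en-1-ol (6β-OH, cis to the isopropenyl group)
Conditions: TBAF (4 equiv), THF, 45 °C
Reagents that add atoms: none
Why: Fluoride-mediated desilylation should cleave both the secondary allylic and the tertiary silyl ether without touching any stereocentre.

Step 8
Reactants: 11 the cis-diol
Product: 12 (1S,4S,6S)-4-[(3R)-3-hydroxy-3-methylpent-4-en-1-yl]-3-methyl-5-methylidene-6-(prop-1-en-2-yl)cyclohex-2-en-1-yl butanoate (6α-ester, trans to the isopropenyl group and the side chain)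
Conditions: n-PrCO2H, PPh3, DIAD, toluene, 0 °C → rt
Reagents that add atoms: butanoic acid, CCCC(=O)O
Why: In this Mitsunobu esterification only the secondary allylic alcohol is activated (the tertiary carbinol is inert) and butanoate should displace the β-oxyphosphonium group by SN2 from the unhindered α-face, inverting C6 to the 6α-ester required in the target.

Step 9
Reactants: 12 the 6α-butanoate 1,4-diene; 13 2,3-bis(phenylsulfonyl)prop-1-ene
Product: 16 (13R)-13-hydroxy-2-(phenylsulfonyl)labda-7,14-dien-6α-yl butanoate (5S,6S,9S,10R; C2 epimer mixture), via C4-allylated vinyl sulfone 14 (not isolated), via C10-allylated vinyl sulfone 15 (not isolated)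
Conditions: 13 (1.1 equiv), Fe(acac)3 (30 mol%), PhSiH3 (3 equiv), EtOH/ethylene glycol 5:1, 0.05 M, 60 °C
Reagents that add atoms: none
Why: Proposed new method: the iron hydride formed from Fe(acac)3 and PhSiH3 transfers H• to the =CH2 terminus of one of the two 1,1-disubstituted alkenes of 12, the tertiary radical (C4 or C10) adds to the CH2= terminus of 13 and the α-sulfonyl radical expels PhSO2• to leave a new vinyl sulfone (14 or 15), after which a second hydrogen-atom transfer to the remaining alkene gives the other tertiary radical, which adds to the vinyl sulfone terminus and is reduced and protonated to 16; the closest known reaction types are the Fe(acac)3/PhSiH3 reductive olefin–acceptor (Giese) coupling with vinyl sulfones and radical allylation by addition–fragmentation on 2-substituted allyl sulfones, merged here into a (3+3) annulation. Ring A is closed by a 6-endo-trig radical conjugate addition, the 5-exo mode being disfavoured because it would attack the sulfonyl-bearing carbon. C10 is the only new stereocentre that matters: the C1–C10 bond should form on the α-face, anti to the β-oriented C9 side chain and with the C5–C4 bond equatorial, through a chair-like transition state with the incipient angular methyl axial (as in radical polyene bicyclisations), giving the trans-decalin with 10β-methyl, while C2 forms as an epimer mixture that step 10 erases. The step needs hydrogen-atom transfer to the two 1,1-disubstituted alkenes in preference to the trisubstituted C7=C8 alkene (hindered, deactivated by the allylic ester) and the monosubstituted vinyl group (slower, secondary radical), and ring closure in preference to a second intermolecular addition, which 1.1 equiv of 13 at 0.05 M should secure. The 1,4-relationship of the two alkenes excludes their mutual cyclisation (three- or four-membered rings), and the two H atoms delivered create the second C4 methyl and the C10 methyl.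

Step 10
Reactants: 16 the C2 sulfone
Product: 17 (13R)-13-hydroxylabda-7,14-dien-6α-yl butanoate (5S,6S,9S,10R,13R), the target
Conditions: SmI2 (6 equiv), HMPA, t-BuOH, THF, −20 °C → rt
Reagents that add atoms: none
Why: Single-electron reductive desulfonylation (fragmentation of the sulfone radical anion, second electron transfer, protonation) should cleave the secondary C2–SO2Ph bond and converge both C2 epimers, while the allylic butanoate, the tertiary allylic alcohol and the alkenes are not reduced and no stereocentre is touched.

## Compound list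

1 | (R)-(−)-linalool | C=C[C@](C)(O)CCC=C(C)C | starting material
2 | (2E,6R)-6-hydroxy-2,6-dimethylocta-2,7-dienal | C=C[C@](C)(O)CC/C=C(\C)C=O | intermediate
3 | (3R,6E)-9-methoxy-3,7-dimethylnona-1,6,8-trien-3-ol (8E/8Z mixture; not isolated) | C=C[C@](C)(O)CC/C=C(\C)C=COC | intermediate
4 | (7R)-7-hydroxy-3,7-dimethylnona-2,8-dienal (2E/2Z mixture) | C=C[C@](C)(O)CCCC(C)=CC=O | intermediate
5 | (1E,3E,7R)-1,7-bis[(tert-butyldimethylsilyl)oxy]-3,7-dimethylnona-1,3,8-triene | C=C[C@](C)(O[Si](C)(C)C(C)(C)C)CC/C=C(C)/C=C/O[Si](C)(C)C(C)(C)C | intermediate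
6 | (±)-pent-4-yn-2-ol | CC(O)CC#C | starting material
7 | pent-4-yn-2-one (not isolated) | CC(=O)CC#C | intermediate
8 | penta-3,4-dien-2-one | CC(=O)C=C=C | intermediate
9 | 1-[(1S,2R,5S)-2-[(tert-butyldimethylsilyl)oxy]-5-[(3R)-3-[(tert-butyldimethylsilyl)oxy]-3-methylpent-4-en-1-yl]-4-methyl-6-methylidenecyclohex-3-en-1-yl]ethan-1-one | C=C[C@](C)(O[Si](C)(C)C(C)(C)C)CC[C@H]1C(C)=C[C@@H](O[Si](C)(C)C(C)(C)C)[C@@H](C(C)=O)C1=C | intermediate
10 | tert-butyl{[(1R,4S,6S)-4-[(3R)-3-[(tert-butyldimethylsilyl)oxy]-3-methylpent-4-en-1-yl]-3-methyl-5-methylidene-6-(prop-1-en-2-yl)cyclohex-2-en-1-yl]oxy}dimethylsilane | C=C[C@](C)(O[Si](C)(C)C(C)(C)C)CC[C@H]1C(C)=C[C@@H](O[Si](C)(C)C(C)(C)C)[C@@H](C(C)=C)C1=C | intermediate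
11 | (1R,4S,6S)-4-[(3R)-3-hydroxy-3-methylpent-4-en-1-yl]-3-methyl-5-methylidene-6-(prop-1-en-2-yl)cyclohex-2-en-1-ol | C=C[C@](C)(O)CC[C@H]1C(C)=C[C@@H](O)[C@@H](C(C)=C)C1=C | intermediate
12 | (1S,4S,6S)-4-[(3R)-3-hydroxy-3-methylpent-4-en-1-yl]-3-methyl-5-methylidene-6-(prop-1-en-2-yl)cyclohex-2-en-1-yl butanoate | C=C[C@](C)(O)CC[C@H]1C(C)=C[C@H](OC(=O)CCC)[C@@H](C(C)=C)C1=C | intermediate
13 | 2,3-bis(phenylsulfonyl)prop-1-ene | C=C(CS(=O)(=O)c1ccccc1)S(=O)(=O)c1ccccc1 | starting material
14 | (1S,4S,6S)-4-[(3R)-3-hydroxy-3-methylpent-4-en-1-yl]-3-methyl-5-methylidene-6-[2-methyl-4-(phenylsulfonyl)pent-4-en-2-yl]cyclohex-2-en-1-yl butanoate (not isolated) | C=C[C@](C)(O)CC[C@H]1C(C)=C[C@H](OC(=O)CCC)[C@@H](C(C)(C)CC(=C)S(=O)(=O)c2ccccc2)C1=C | intermediate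
15 | (1S,4S,5R,6S)-4-[(3R)-3-hydroxy-3-methylpent-4-en-1-yl]-3,5-dimethyl-5-[2-(phenylsulfonyl)prop-2-en-1-yl]-6-(prop-1-en-2-yl)cyclohex-2-en-1-yl butanoate (not isolated) | C=C[C@](C)(O)CC[C@H]1C(C)=C[C@H](OC(=O)CCC)[C@@H](C(C)=C)[C@]1(C)CC(=C)S(=O)(=O)c2ccccc2 | intermediate
16 | (13R)-13-hydroxy-2-(phenylsulfonyl)labda-7,14-dien-6α-yl butanoate (5S,6S,9S,10R; C2 epimers) | C=C[C@](C)(O)CC[C@H]1C(C)=C[C@H](OC(=O)CCC)[C@H]2C(C)(C)CC(S(=O)(=O)c3ccccc3)C[C@]12C | intermediate
17 | (13R)-13-hydroxylabda-7,14-dien-6α-yl butanoate (5S,6S,9S,10R,13R) | C=C[C@](C)(O)CC[C@H]1C(C)=C[C@H](OC(=O)CCC)[C@H]2C(C)(C)CCC[C@]12C | target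

## Step count and risks

Total step count: 10. Longest linear sequence: 9 (steps 1–3 and 5–10, from linalool).

Steps most likely to fail:

1. Step 9 (proposed new method). What may go wrong is that the second tertiary radical adds to another molecule of 13, or that hydrogen-atom transfer reaches the vinyl group or the ring alkene, so that open-chain, doubly allylated or over-reduced material forms instead of ring A. The fallback makes the two bonds in two separate flasks, each by a known reaction type. Setting out from 12, an Fe(acac)3/PhSiH3 radical allylation by addition–fragmentation is run with 13 as the limiting reagent and stopped at partial conversion, and the mono-adducts 14 and 15 are isolated together and unreacted 12 is recycled. In a second flask, a hydrogen-atom-transfer-initiated intramolecular Giese cyclisation onto the vinyl sulfone at high dilution (0.005 M, no external acceptor) closes ring A, and the route is rejoined at 16. This fallback makes no compound outside the list (none, F0).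

2. Step 5. What may go wrong is insufficient facial control by the catalyst, or acid-induced decomposition of the silyl dienol ether before cycloaddition. The fallback sets out from 5 and 8 and runs the Diels–Alder reaction thermally without catalyst (toluene, 70 °C), which should give 9 together with its ring-antipodal all-cis diastereomer, the (1R,2S,5R)-ketone F1. The mixture is carried through the Petasis methylenation (10 plus the diastereomeric bis-silyl ether F2) and the desilylation (11 plus the diastereomeric diol F3). Lipase-catalysed acylation (Candida antarctica lipase B, vinyl acetate, MTBE) should then, by the empirical size rule for secondary alcohols, acetylate the (R)-configured carbinol of 11 to the allylic acetate F4 and leave F3. After chromatographic separation, K2CO3/MeOH returns 11, where the route is rejoined.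

3. Step 8. What may go wrong is E2 elimination of the activated alcohol towards a conjugated triene (the C5–H is doubly allylic and anti to the leaving group) or SN2′ attack, in place of clean SN2 inversion.

Further compounds

F0 | step 9 | none | none
F1 | step 5 | 1-[(1R,2S,5R)-2-[(tert-butyldimethylsilyl)oxy]-5-[(3R)-3-[(tert-butyldimethylsilyl)oxy]-3-methylpent-4-en-1-yl]-4-methyl-6-methylidenecyclohex-3-en-1-yl]ethan-1-one | C=C[C@](C)(O[Si](C)(C)C(C)(C)C)CC[C@@H]1C(C)=C[C@H](O[Si](C)(C)C(C)(C)C)[C@H](C(C)=O)C1=C
F2 | step 5 | tert-butyl{[(1S,4R,6R)-4-[(3R)-3-[(tert-butyldimethylsilyl)oxy]-3-methylpent-4-en-1-yl]-3-methyl-5-methylidene-6-(prop-1-en-2-yl)cyclohex-2-en-1-yl]oxy}dimethylsilane | C=C[C@](C)(O[Si](C)(C)C(C)(C)C)CC[C@@H]1C(C)=C[C@H](O[Si](C)(C)C(C)(C)C)[C@H](C(C)=C)C1=C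
F3 | step 5 | (1S,4R,6R)-4-[(3R)-3-hydroxy-3-methylpent-4-en-1-yl]-3-methyl-5-methylidene-6-(prop-1-en-2-yl)cyclohex-2-en-1-ol | C=C[C@](C)(O)CC[C@@H]1C(C)=C[C@H](O)[C@H](C(C)=C)C1=C
F4 | step 5 | (1R,4S,6S)-4-[(3R)-3-hydroxy-3-methylpent-4-en-1-yl]-3-methyl-5-methylidene-6-(prop-1-en-2-yl)cyclohex-2-en-1-yl acetate | C=C[C@](C)(O)CC[C@H]1C(C)=C[C@@H](OC(C)=O)[C@@H](C(C)=C)C1=C
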